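The runs are calculated with made-up constants; noise was put on by code.

Time showed me the trouble first. In Wednesday's flask, the very flask asked about, target slowed 3.74-fold after the first reading, more than the 1.48-fold that the fall in starting material, squared, allows. Then it stopped with 76.7% of starting material still there. I read that as kinetic control, a dying catalyst, not an equilibrium.

| flask | starting material | partner | second substrate | protic impurity | free catalyst | temperature | remark | time |
|---|---|---|---|---|---|---|---|---|
| Wednesday's | 0.050 M | 0.050 M | 0.050 M | 0.050 M | 0.14 mM | 25 °C | the very flask that is asked about, followed so far |  |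
| Friday's | 0.050 M | 0.050 M | 0.050 M | 0.050 M | 0.14 mM | 31 °C | run made earlier |  |
| flask | 0.050 M | 0.0500 M | 0.0500 M | 0.0500 M | 0.14 mM | 25 °C |  | 25 h |

| run | time / h | target / % | starting material / % |
|---|---|---|---|
| Wednesday's | 1.50 | 10.9 | 88.8 |
| Wednesday's | 5.00 | 17.7 | 82.1 |
| Wednesday's | 8.00 | 20.1 | 78.8 |
| Wednesday's | 15.0 | 23.3 | 77.6 |
| Wednesday's | 20.0 | 23.3 | 76.8 |
| Wednesday's | 25.0 | 23.4 | 76.7 |
| Friday's | 1.50 | 14.1 | 86.5 |
| Friday's | 5.00 | 18.4 | 80.7 |
| Friday's | 8.00 | 20.0 | 79.4 |
| Friday's | 15.0 | 22.3 | 78.9 |
| Friday's | 20.0 | 22.6 | 77.4 |
| Friday's | 25.0 | 22.0 | 77.8 |

(scatter of a reading: 0.5 percentage points)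

- south: at 25 h add partner, 100% of the amount charged, then wait 25 h
- south-west: change nothing and wait 25 h more
- north-west: at 25 h add free catalyst, 50.0% of the amount charged, then wait 25 h
- west: at 25 h raise the temperature by 25 K, then wait 25 h
- north-east: at 25 h take out 90% of the target then present, then wait 25 h

- removed target is counted in
- additions bring no volume worth counting

- target, in percent of the starting material first charged, at 25 h
- the remedy with the largest gain of target, or "none" below 2 percentage points (south / south-west / north-west / west / north-east / none)
- target present, with what was taken out counted in, in percent of the starting material first charged, after north-west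
- target present, with what was taken out counted in, in percent of the starting material first charged, after north-east

Suppose the catalyst is lost in pairs. Then target climbs by equal steps per doubling of time. A larger dose dies faster in proportion, so a doubling of dose counts as a doubling of time. I named this step the doubling gain, the points of target per doubling while the catalyst dies, and read it from the early readings:

D = 3.8 percentage points

The plateau gave me "now":

plateau = 23.3%

For north-west I bracketed the answer. From below, I treated the added catalyst as if it had been in the charge from the start:

lower = 25.6%

From above, I took a half dose in a fresh mixture, one doubling below the plateau, at 19.5%. I scaled that by the starting material left, squared, with partner taken as no higher than starting material, the two being charged alike and used one for one in target: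

upper = 34.8%

The lower end already gains 2.3 points, so I chose north-west. Removed target revives no catalyst, so I put g5 at the plateau.

The forecast, saying it “fits a mildly exothermic equilibrium”, gave 23.4%, south, g3 23.6%, below my bracket, and g5 36%.

The flask gave 23.6%, best north-west, g3 30.5%, inside my bracket, and g5 24.4%.

    starting material + partner + free catalyst → free catalyst + target (k = 390 L² mol⁻² min⁻¹, Ea = 49.0 kJ mol⁻¹)
    second substrate + partner + free catalyst → free catalyst + second product (k = 19.0 L² mol⁻² min⁻¹, Ea = 54.0 kJ mol⁻¹)
    2 free catalyst → spent catalyst A (k = 71.0 L mol⁻¹ min⁻¹, Ea = 62.0 kJ mol⁻¹)
    partner + protic impurity → quenched reagent (k = 0.0120 L mol⁻¹ min⁻¹, Ea = 67.0 kJ mol⁻¹)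
    partner + free catalyst → spent catalyst B (k = 0.0390 L mol⁻¹ min⁻¹, Ea = 65.0 kJ mol⁻¹)
    (constants at 25 °C)

Free catalyst's first half-life by pairing alone was 0.838 h, against 19 h for partner by protic impurity alone. At 25.0 h the flask held 1.43% of its catalyst in working form, with 76% of starting material and 36% of partner left.

The neighbour flask charged with 5.6 × 10⁻⁴ M of free catalyst stands 2.00 doublings above the recipe, so 3.8 points per doubling gives 31.0%. The simulation of that neighbour gives 32.8%.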